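The route rests on cutting ring C (O1, C2, C3, C4, C4a, C8a) at C3–C4. Because C4 is a ketone carbon flanked by the C3 methylene, this bond can be forged as the alkene of a cyclic silyl enol ether by ring-closing metathesis, which closes ring C in one operation without disturbing the C2 stereocentre set earlier by iridium-catalysed allylic etherification. The metathesis precursor is the tert-butyldimethylsilyl enol ether of an acetophenone carrying the (S)-1-(chromenyl)allyl ether at O1 and the prenyl group stored as an O7 1,1-dimethylallyl ether; hydrolysis and an O7-to-C8 Claisen shift then finish the target.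

Key step: step 9

Assumption: the (Sa,S,S) enantiomer of the binaphthol-derived bis(1-phenylethyl)phosphoramidite is taken to deliver the (S)-configured aryl ether, by analogy with the usual sense of induction for heteroatom nucleophiles; should the sense prove opposite, the mirror-image ligand is used.

Step 1
Reactants: 1 2,4-dihydroxyacetophenone; 2 3-chloro-3-methylbut-1-yne
Product: 3 1-[2-hydroxy-4-(2-methylbut-3-yn-2-yloxy)phenyl]ethanone
Conditions: K2CO3, KI (cat.), CuI (cat.), acetone, 55 °C
Reagents that add atoms: none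
Why: The 4-OH is the more acidic phenol and is not tied up in the hydrogen bond to the acetyl group, so copper-assisted Williamson-type etherification with the tertiary propargylic chloride should give the mono-ether at O4.

Step 2
Reactants: 3 1-[2-hydroxy-4-(2-methylbut-3-yn-2-yloxy)phenyl]ethanone
Product: 4 1-[2-hydroxy-4-(2-methylbut-3-en-2-yloxy)phenyl]ethanone
Conditions: H2 (1 atm), Pd/CaCO3 poisoned with Pb(OAc)2 (Lindlar type), quinoline, EtOAc, rt
Reagents that add atoms: none
Why: Lindlar semihydrogenation on the poisoned palladium surface should stop at the terminal alkene and leave the aryl ketone untouched.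

Step 3
Reactants: 5 methyl (E)-4-hydroxycinnamate; 2 3-chloro-3-methylbut-1-yne
Product: 6 methyl (E)-3-[4-(2-methylbut-3-yn-2-yloxy)phenyl]acrylate
Conditions: K2CO3, KI (cat.), CuI (cat.), acetone, 55 °C
Reagents that add atoms: none
Why: The same copper-assisted Williamson-type etherification should convert the single phenol into the aryl 1,1-dimethylpropargyl ether, the unsaturated ester being inert to K2CO3 in acetone.

Step 4
Reactants: 6 methyl (E)-3-[4-(2-methylbut-3-yn-2-yloxy)phenyl]acrylate
Product: 8 methyl (E)-3-(2,2-dimethyl-2H-chromen-6-yl)acrylate, via allenyl phenol 7 (not isolated)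
Conditions: PhNEt2, 180 °C
Reagents that add atoms: none
Why: An aromatic propargyl Claisen rearrangement to either of the two equivalent ortho positions gives allenyl phenol 7, which should close to the 2,2-dimethyl-2H-chromene by 1,5-hydrogen shift and oxa-6π electrocyclisation.

Step 5
Reactants: 8 methyl (E)-3-(2,2-dimethyl-2H-chromen-6-yl)acrylate
Product: 10 (E)-3-(2,2-dimethyl-2H-chromen-6-yl)prop-2-en-1-ol, via enal 9 (not isolated)
Conditions: i-Bu2AlH (2.5 equiv), CH2Cl2, −78 → 0 °C; aq. KNaC4H4O6 work-up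
Reagents that add atoms: none
Why: 1,2-Hydride reduction of the enoate by the aluminium hydride passes through enal 9 to the allylic alcohol and should not touch either alkene.

Step 6
Reactants: 10 (E)-3-(2,2-dimethyl-2H-chromen-6-yl)prop-2-en-1-ol
Product: 11 (E)-3-(2,2-dimethyl-2H-chromen-6-yl)allyl methyl carbonate
Conditions: ClCO2Me, pyridine, CH2Cl2, 0 °C
Reagents that add atoms: methyl chloroformate, COC(=O)Cl
Why: Acylation of the primary allylic alcohol with a chloroformate under pyridine (carbonate formation) is straightforward and installs the leaving group for the allylic substitution.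

Step 7
Reactants: 4 1-[2-hydroxy-4-(2-methylbut-3-en-2-yloxy)phenyl]ethanone; 11 (E)-3-(2,2-dimethyl-2H-chromen-6-yl)allyl methyl carbonate
Product: 13 (S)-1-[2-[1-(2,2-dimethyl-2H-chromen-6-yl)allyloxy]-4-(2-methylbut-3-en-2-yloxy)phenyl]ethanone, via lithium phenoxide 12 (not isolated)
Conditions: 4 (1.3 equiv), LiOt-Bu, THF, 0 °C; then 11, [Ir(cod)Cl]2 (2 mol%, monovalent iridium), (Sa,S,S)-phosphoramidite (4 mol%), n-PrNH2 (catalyst pre-activation), THF, 25–40 °C
Reagents that add atoms: none
Why: In this iridium-catalysed asymmetric allylic etherification the cyclometalated iridium–phosphoramidite complex ionises carbonate 11 to an allyl complex and aryloxide 12 attacks its aryl-bearing terminus anti to the metal on the face left open by the ligand, so the branched ether should form with the (S) configuration fixed by the (Sa,S,S) ligand.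

Step 8
Reactants: 13 (S)-1-[2-[1-(2,2-dimethyl-2H-chromen-6-yl)allyloxy]-4-(2-methylbut-3-en-2-yloxy)phenyl]ethanone
Product: 15 tert-butyl[(1-{2-[(S)-1-(2,2-dimethyl-2H-chromen-6-yl)allyloxy]-4-(2-methylbut-3-en-2-yloxy)phenyl}vinyl)oxy]dimethylsilane, via potassium enolate 14 (not isolated)
Conditions: KN(SiMe3)2, THF, −78 °C; then TBSCl, −78 → 0 °C
Reagents that add atoms: tert-butyldimethylsilyl chloride, CC(C)(C)[Si](C)(C)Cl
Why: Kinetic deprotonation of the only enolisable position (the acetyl methyl) and O-silylation of potassium enolate 14 (silyl enol ether formation) should leave the C2 centre alone, and the base-only conditions avoid ionising the two acid-labile allylic aryl ethers.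

Step 9
Reactants: 15 tert-butyl[(1-{2-[(S)-1-(2,2-dimethyl-2H-chromen-6-yl)allyloxy]-4-(2-methylbut-3-en-2-yloxy)phenyl}vinyl)oxy]dimethylsilane
Product: 16 (S)-4-(tert-butyldimethylsilyloxy)-2-(2,2-dimethyl-2H-chromen-6-yl)-7-(2-methylbut-3-en-2-yloxy)-2H-chromene
Conditions: second-generation Grubbs catalyst RuCl2(H2IMes)(PCy3)(=CHPh) (10 mol%), PhMe (0.005 M), 60 °C, Ar
Reagents that add atoms: none
Why: In this ring-closing olefin metathesis the ruthenium benzylidene should load on the monosubstituted vinyl group next to C2, and the resulting alkylidene adds across the 1,1-disubstituted silyl enol ether through a ruthenacyclobutane whose cycloreversion forms the C3=C4 bond and expels ethylene. The closest known reaction type is the ring-closing metathesis of acyclic silyl enol ethers with terminal alkenes to cyclic silyl enol ethers. Ring C closes as a six-membered ring by intramolecular union of the two internal alkene carbons C3 and C4, a favoured ring size under high dilution. No stereocentre is created, and C2, which is adjacent to the reacting vinyl group but takes no part in the bond reorganisation, is carried through unchanged. The selectivity needed is reaction of the vinyl and enol ether pair alone among four alkenes: no other pairing can give an unstrained common ring, the O7 vinyl group sits on a quaternary carbon, the chromene alkene is an endocyclic cis-disubstituted styrene, and dilution suppresses intermolecular cross-metathesis.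

Step 10
Reactants: 16 (S)-4-(tert-butyldimethylsilyloxy)-2-(2,2-dimethyl-2H-chromen-6-yl)-7-(2-methylbut-3-en-2-yloxy)-2H-chromene
Product: 17 (S)-2-(2,2-dimethyl-2H-chromen-6-yl)-7-(2-methylbut-3-en-2-yloxy)chroman-4-one
Conditions: Bu4NF, AcOH, THF, 0 °C
Reagents that add atoms: none
Why: Fluoride attacks silicon and acetic acid protonates C3 as the enolate is released (buffered desilylation of a silyl enol ether), giving the ketone under near-neutral conditions that should spare the tertiary allyl ether, the chromene and the base-sensitive C2–O1 bond.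

Step 11
Reactants: 17 (S)-2-(2,2-dimethyl-2H-chromen-6-yl)-7-(2-methylbut-3-en-2-yloxy)chroman-4-one
Product: 19 (S)-7-hydroxy-2-(2,2-dimethyl-2H-chromen-6-yl)-8-(3-methylbut-2-enyl)chroman-4-one, via dienone 18 (not isolated)
Conditions: PhMe, 120 °C, sealed tube, degassed
Reagents that add atoms: none
Why: In this aromatic Claisen rearrangement the 1,1-dimethylallyl aryl ether should undergo a concerted [3,3] shift with allyl inversion to C8, the ortho position reached through the C7–C8 bond of higher double-bond character in 7-oxygenated chroman-4-ones, after which dienone 18 tautomerises to the phenol while C2, remote from the reacting array, keeps its configuration.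

Compound list
1 | 2,4-dihydroxyacetophenone | CC(=O)c1ccc(O)cc1O | starting material
2 | 3-chloro-3-methylbut-1-yne | CC(C)(Cl)C#C | starting material
3 | 1-[2-hydroxy-4-(2-methylbut-3-yn-2-yloxy)phenyl]ethanone | CC(=O)c1ccc(OC(C)(C)C#C)cc1O | intermediate
4 | 1-[2-hydroxy-4-(2-methylbut-3-en-2-yloxy)phenyl]ethanone | CC(=O)c1ccc(OC(C)(C)C=C)cc1O | intermediate
5 | methyl (E)-4-hydroxycinnamate | COC(=O)/C=C/c1ccc(O)cc1 | starting material
6 | methyl (E)-3-[4-(2-methylbut-3-yn-2-yloxy)phenyl]acrylate | COC(=O)/C=C/c1ccc(OC(C)(C)C#C)cc1 | intermediate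
7 | methyl (E)-3-[4-hydroxy-3-(3-methylbuta-1,2-dienyl)phenyl]acrylate (allenyl phenol, not isolated) | COC(=O)/C=C/c1ccc(O)c(C=C=C(C)C)c1 | intermediate
8 | methyl (E)-3-(2,2-dimethyl-2H-chromen-6-yl)acrylate | COC(=O)/C=C/c1ccc2c(c1)C=CC(C)(C)O2 | intermediate
9 | (E)-3-(2,2-dimethyl-2H-chromen-6-yl)acrylaldehyde (enal, not isolated) | O=C/C=C/c1ccc2c(c1)C=CC(C)(C)O2 | intermediate
10 | (E)-3-(2,2-dimethyl-2H-chromen-6-yl)prop-2-en-1-ol | OC/C=C/c1ccc2c(c1)C=CC(C)(C)O2 | intermediate
11 | (E)-3-(2,2-dimethyl-2H-chromen-6-yl)allyl methyl carbonate | COC(=O)OC/C=C/c1ccc2c(c1)C=CC(C)(C)O2 | intermediate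
12 | lithium 2-acetyl-5-(2-methylbut-3-en-2-yloxy)phenoxide (not isolated) | CC(=O)c1ccc(OC(C)(C)C=C)cc1[O-].[Li+] | intermediate
13 | (S)-1-[2-[1-(2,2-dimethyl-2H-chromen-6-yl)allyloxy]-4-(2-methylbut-3-en-2-yloxy)phenyl]ethanone | C=CC(C)(C)Oc1ccc(C(C)=O)c(O[C@@H](C=C)c2ccc3c(c2)C=CC(C)(C)O3)c1 | intermediate
14 | potassium enolate of 13 (not isolated) | C=CC(C)(C)Oc1ccc(C(=C)[O-])c(O[C@@H](C=C)c2ccc3c(c2)C=CC(C)(C)O3)c1.[K+] | intermediate
15 | tert-butyl[(1-{2-[(S)-1-(2,2-dimethyl-2H-chromen-6-yl)allyloxy]-4-(2-methylbut-3-en-2-yloxy)phenyl}vinyl)oxy]dimethylsilane | C=CC(C)(C)Oc1ccc(C(=C)O[Si](C)(C)C(C)(C)C)c(O[C@@H](C=C)c2ccc3c(c2)C=CC(C)(C)O3)c1 | intermediate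
16 | (S)-4-(tert-butyldimethylsilyloxy)-2-(2,2-dimethyl-2H-chromen-6-yl)-7-(2-methylbut-3-en-2-yloxy)-2H-chromene | C=CC(C)(C)Oc1ccc2c(c1)O[C@H](c1ccc3c(c1)C=CC(C)(C)O3)C=C2O[Si](C)(C)C(C)(C)C | intermediate
17 | (S)-2-(2,2-dimethyl-2H-chromen-6-yl)-7-(2-methylbut-3-en-2-yloxy)chroman-4-one | C=CC(C)(C)Oc1ccc2c(c1)O[C@H](c1ccc3c(c1)C=CC(C)(C)O3)CC2=O | intermediate
18 | (2S)-2-(2,2-dimethyl-2H-chromen-6-yl)-8-(3-methylbut-2-enyl)-2,3-dihydro-8H-chromene-4,7-dione (ortho-dienone, C8 epimers, not isolated) | CC(C)=CCC1C(=O)C=CC2=C1O[C@H](c1ccc3c(c1)C=CC(C)(C)O3)CC2=O | intermediate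
19 | (S)-7-hydroxy-2-(2,2-dimethyl-2H-chromen-6-yl)-8-(3-methylbut-2-enyl)chroman-4-one | CC(C)=CCc1c(O)ccc2c1O[C@H](c1ccc3c(c1)C=CC(C)(C)O3)CC2=O | target

Total step count: 11. Longest linear sequence: 9 steps (from 5 through steps 3 to 11).

Steps most likely to fail

Step 9. The ruthenium alkylidene may be diverted onto the terminal alkene of the O7 1,1-dimethylallyl group, giving cross-metathesis and oligomers, or ruthenium hydride species may isomerise the allylic ether before closure. The fallback closes the ring with O7 carried as an inert silyl ether and attaches the five-carbon unit afterwards.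
- It sets out from 1: selective 4-O-silylation (TIPSCl, imidazole, DMF) gives 1-[2-hydroxy-4-(triisopropylsilyloxy)phenyl]ethanone F1.
- Iridium-catalysed etherification with 11 as in step 7 gives (S)-1-[2-[1-(2,2-dimethyl-2H-chromen-6-yl)allyloxy]-4-(triisopropylsilyloxy)phenyl]ethanone F2.
- KN(SiMe3)2 and TBSCl give the silyl enol ether tert-butyl[(1-{2-[(S)-1-(2,2-dimethyl-2H-chromen-6-yl)allyloxy]-4-(triisopropylsilyloxy)phenyl}vinyl)oxy]dimethylsilane F3, which holds only two terminal alkenes.
- Ring-closing metathesis gives (S)-4-(tert-butyldimethylsilyloxy)-2-(2,2-dimethyl-2H-chromen-6-yl)-7-(triisopropylsilyloxy)-2H-chromene F4.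
- Bu4NF/AcOH removes both silyl groups to give (S)-7-hydroxy-2-(2,2-dimethyl-2H-chromen-6-yl)chroman-4-one F5.
- Palladium-catalysed O-allylation of F5 with methyl 2-methylbut-3-en-2-yl carbonate F6 (made from 2-methylbut-3-en-2-ol, n-BuLi and ClCO2Me; coupling with Pd(PPh3)4, zerovalent palladium, THF, 0 °C) should give the tertiary ether under kinetic control and rejoins the route at 17.

Step 7. The chelated, electron-poor ortho-acyl aryloxide may attack the allyl–iridium intermediate too slowly, and the doubly activated branched ether may re-ionise on the metal, eroding branched selectivity and enantiomeric purity. The fallback separates the setting of the stereocentre from the attachment of the phenol.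
- It sets out from 11: iridium-catalysed allylic substitution with the strongly nucleophilic silanolate Et3SiOK ([Ir(cod)Cl]2, the mirror-image (Ra,R,R) ligand, CH2Cl2, rt) gives (R)-triethyl{[1-(2,2-dimethyl-2H-chromen-6-yl)allyl]oxy}silane F7.
- Bu4NF gives (R)-1-(2,2-dimethyl-2H-chromen-6-yl)prop-2-en-1-ol F8.
- Mitsunobu coupling of F8 with phenol 4 (PPh3, DIAD, PhMe, −20 °C) should proceed with inversion and returns to the route at 13.

Step 11. The allyl unit may be delivered partly to C6, and C2 may lose configuration through reversible opening of ring C at the temperature of the shift. The fallback moves the sigmatropic shift to the achiral acetophenone stage, where the hydrogen-bonded 2-OH directs it to the carbon between the two oxygens, and builds ring C by the classical chalcone route.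
- It sets out from 4: heating (PhMe, 120 °C) gives 1-[2,4-dihydroxy-3-(3-methylbut-2-enyl)phenyl]ethanone F9.
- In parallel, 4-hydroxybenzaldehyde and 2 give, by the chemistry of steps 3 and 4, 4-(2-methylbut-3-yn-2-yloxy)benzaldehyde F10 and then 2,2-dimethyl-2H-chromene-6-carbaldehyde F11.
- Claisen–Schmidt condensation of F9 with F11 (KOH, EtOH, rt) gives (E)-1-[2,4-dihydroxy-3-(3-methylbut-2-enyl)phenyl]-3-(2,2-dimethyl-2H-chromen-6-yl)prop-2-en-1-one F12.
- Oxa-Michael cyclisation (NaOAc, EtOH, reflux) gives racemic 7-hydroxy-2-(2,2-dimethyl-2H-chromen-6-yl)-8-(3-methylbut-2-enyl)chroman-4-one F13.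
- Preparative chromatography on a chiral stationary phase secures the (S)-enantiomer and comes back to the route at 19; the other enantiomer can be recycled by base-mediated equilibration.

Further compounds
F1 | step 9 | 1-[2-hydroxy-4-(triisopropylsilyloxy)phenyl]ethanone | CC(=O)c1ccc(O[Si](C(C)C)(C(C)C)C(C)C)cc1O
F2 | step 9 | (S)-1-[2-[1-(2,2-dimethyl-2H-chromen-6-yl)allyloxy]-4-(triisopropylsilyloxy)phenyl]ethanone | CC(=O)c1ccc(O[Si](C(C)C)(C(C)C)C(C)C)cc1O[C@@H](C=C)c1ccc2c(c1)C=CC(C)(C)O2
F3 | step 9 | tert-butyl[(1-{2-[(S)-1-(2,2-dimethyl-2H-chromen-6-yl)allyloxy]-4-(triisopropylsilyloxy)phenyl}vinyl)oxy]dimethylsilane | C=C(O[Si](C)(C)C(C)(C)C)c1ccc(O[Si](C(C)C)(C(C)C)C(C)C)cc1O[C@@H](C=C)c1ccc2c(c1)C=CC(C)(C)O2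
F4 | step 9 | (S)-4-(tert-butyldimethylsilyloxy)-2-(2,2-dimethyl-2H-chromen-6-yl)-7-(triisopropylsilyloxy)-2H-chromene | CC(C)[Si](C(C)C)(C(C)C)Oc1ccc2c(c1)O[C@H](c1ccc3c(c1)C=CC(C)(C)O3)C=C2O[Si](C)(C)C(C)(C)C
F5 | step 9 | (S)-7-hydroxy-2-(2,2-dimethyl-2H-chromen-6-yl)chroman-4-one | Oc1ccc2c(c1)O[C@H](c1ccc3c(c1)C=CC(C)(C)O3)CC2=O
F6 | step 9 | methyl 2-methylbut-3-en-2-yl carbonate | COC(=O)OC(C)(C)C=C
F7 | step 7 | (R)-triethyl{[1-(2,2-dimethyl-2H-chromen-6-yl)allyl]oxy}silane | CC[Si](CC)(CC)O[C@H](C=C)c1ccc2c(c1)C=CC(C)(C)O2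
F8 | step 7 | (R)-1-(2,2-dimethyl-2H-chromen-6-yl)prop-2-en-1-ol | O[C@H](C=C)c1ccc2c(c1)C=CC(C)(C)O2
F9 | step 11 | 1-[2,4-dihydroxy-3-(3-methylbut-2-enyl)phenyl]ethanone | CC(=O)c1ccc(O)c(CC=C(C)C)c1O
F10 | step 11 | 4-(2-methylbut-3-yn-2-yloxy)benzaldehyde | O=Cc1ccc(OC(C)(C)C#C)cc1
F11 | step 11 | 2,2-dimethyl-2H-chromene-6-carbaldehyde | O=Cc1ccc2c(c1)C=CC(C)(C)O2
F12 | step 11 | (E)-1-[2,4-dihydroxy-3-(3-methylbut-2-enyl)phenyl]-3-(2,2-dimethyl-2H-chromen-6-yl)prop-2-en-1-one | CC(C)=CCc1c(O)ccc(C(=O)/C=C/c2ccc3c(c2)C=CC(C)(C)O3)c1O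
F13 | step 11 | racemic 7-hydroxy-2-(2,2-dimethyl-2H-chromen-6-yl)-8-(3-methylbut-2-enyl)chroman-4-one | CC(C)=CCc1c(O)ccc2c1OC(c1ccc3c(c1)C=CC(C)(C)O3)CC2=O
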